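**Retrosynthetic overview**
1. The 12-membered dilactone is the only ring formed and is closed last, by Mitsunobu macrolactonization (inversion at the ring B side-chain carbinol); seven benzyl ethers are then removed in one hydrogenolysis.
2. The seco acid comes from a Mitsunobu esterification of the ring B acid 15 with the ring A alcohol 7 (inversion), followed by iodine–magnesium exchange/CO2 on ring A.
3. Both halves come from one achiral iodo-propenylarene 4; ring B gains its extra oxygen by hydroxylation/benzylation of the aryl iodide, and its carboxyl carbon by a later iodination/carboxylation.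
4. All chirality comes from one metal-free reaction type, chiral-ketone (dioxirane) epoxidation of the (E)-alkenes 4 and 9 to (S,S)-epoxides.
5. The epoxides are opened at the benzylic carbon with opposite stereochemical outcomes: inversion (BnOH, BF3·OEt2) for the ring B half, retention (new boron-delivered benzyloxylation) for the ring A half.

Assumption: 3,5-dihydroxy-4-methoxybenzaldehyde (1) and the L-fructose-derived enantiomer of the Shi ketone (a catalyst, made from L-sorbose) are taken as purchasable.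

**Route**

Step 1
Reactants: 1 3,5-dihydroxy-4-methoxybenzaldehyde
Product: 2 3,5-bis(benzyloxy)-4-methoxybenzaldehyde
Conditions: BnBr (2.4 equiv), K2CO3 (3 equiv), DMF, 60 °C
Reagents that add atoms: benzyl bromide, BrCc1ccccc1
Why: Williamson etherification of both phenols; the aldehyde is inert and no stereocentre is involved.

Step 2
Reactants: 2 3,5-bis(benzyloxy)-4-methoxybenzaldehyde
Product: 3 3,5-bis(benzyloxy)-2-iodo-4-methoxybenzaldehyde
Conditions: NIS (1.05 equiv), CF3CO2H (0.3 equiv), MeCN, rt, dark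
Reagents that add atoms: N-iodosuccinimide, O=C1CCC(=O)N1I
Why: Electrophilic aromatic iodination; the two free ring positions are equivalent and each is ortho and para to a benzyloxy group, so one equivalent gives the single mono-iodide.

Step 3
Reactants: 3 3,5-bis(benzyloxy)-2-iodo-4-methoxybenzaldehyde
Product: 4 1,3-bis(benzyloxy)-4-iodo-2-methoxy-5-[(E)-prop-1-en-1-yl]benzene
Conditions: 5-(ethylsulfonyl)-1-phenyl-1H-tetrazole (1.3 equiv), KN(SiMe3)2 (1.25 equiv), DME, −60 °C → rt; then 0.5 M HCl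
Reagents that add atoms: 5-(ethylsulfonyl)-1-phenyl-1H-tetrazole, CCS(=O)(=O)c1nnnn1-c1ccccc1
Why: Julia–Kocienski olefination, which under potassium/DME conditions gives the (E)-propenylarene (minor Z isomer removed by chromatography).

Step 4
Reactants: 4 1,3-bis(benzyloxy)-4-iodo-2-methoxy-5-[(E)-prop-1-en-1-yl]benzene
Product: 5 (2S,3S)-2-[3,5-bis(benzyloxy)-2-iodo-4-methoxyphenyl]-3-methyloxirane
Conditions: L-fructose-derived Shi ketone (0.3 equiv), Oxone (2KHSO5·KHSO4·K2SO4), K2CO3, n-Bu4NHSO4 (cat.), MeCN–CH2(OMe)2–aq. Na2B4O7/Na2H2EDTA buffer (pH 10.5), 0 °C; Na2S2O3 work-up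
Reagents that add atoms: potassium peroxymonosulfate (active salt of Oxone), [K+].[O-]S(=O)(=O)OO
Why: Shi epoxidation (chiral dioxirane organocatalysis) through the spiro transition state for trans-disubstituted olefins; the L-ketone gives the mirror image of the (R,R) sense known for the D-ketone, setting both stereocentres as (2S,3S) from achiral 4, and the thiosulfate work-up returns any over-oxidised aryl iodide.

Step 5
Reactants: 5 (2S,3S)-2-[3,5-bis(benzyloxy)-2-iodo-4-methoxyphenyl]-3-methyloxirane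
Product: 7 (1S,2S)-1-(benzyloxy)-1-[3,5-bis(benzyloxy)-2-iodo-4-methoxyphenyl]propan-2-ol, via borinate ester 6 (not isolated)
Conditions: (C6F5)2BOH (1.3 equiv) + BnOH (1.3 equiv), 4 Å MS, toluene, 40 °C, 1 h; then 5, −40 → 0 °C; MeOH/aq. NaHCO3
Reagents that add atoms: benzyl alcohol, OCc1ccccc1, delivered as benzyloxybis(pentafluorophenyl)borane, Fc1c(F)c(F)c(B(OCc2ccccc2)c2c(F)c(F)c(F)c(F)c2F)c(F)c1F
Why: Proposed new method: the electron-poor borinate (C6F5)2B–OBn binds the epoxide oxygen, the benzylic C–O bond loosens inside the resulting borate ion pair, and the boron-bound benzyloxide (made nucleophilic by four-coordination and held on the face the oxygen is leaving) is passed to the benzylic carbon through a five-membered SNi-type transition state, so C1 keeps its S configuration (retention) and C2 (S) is untouched, giving the (1S,2S) product; the closest known reaction types are the syn-opening of aryl epoxides by triaryl borates and boron-mediated aglycon delivery to 1,2-anhydro sugars, neither shown for an alkoxide carried on a borinate.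

Step 6
Reactants: 4 1,3-bis(benzyloxy)-4-iodo-2-methoxy-5-[(E)-prop-1-en-1-yl]benzene
Product: 9 1,3,4-tris(benzyloxy)-2-methoxy-5-[(E)-prop-1-en-1-yl]benzene, via potassium phenolate 8 (not isolated)
Conditions: Pd2(dba)3 (2 mol%), t-BuXPhos (8 mol%), KOH (4 equiv), 1,4-dioxane–H2O, 100 °C; then BnBr (1.5 equiv), n-Bu4NBr, 80 °C
Reagents that add atoms: potassium hydroxide, [K+].[OH-]; benzyl bromide, BrCc1ccccc1
Why: Buchwald-type palladium-catalysed hydroxylation of the hindered aryl iodide with KOH, then Williamson benzylation of the phenolate in the same flask; the propenyl group and benzyl ethers are inert and no stereocentre is involved.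

Step 7
Reactants: 9 1,3,4-tris(benzyloxy)-2-methoxy-5-[(E)-prop-1-en-1-yl]benzene
Product: 10 (2S,3S)-3-methyl-2-[2,3,5-tris(benzyloxy)-4-methoxyphenyl]oxirane
Conditions: L-fructose-derived Shi ketone (0.3 equiv), Oxone (2KHSO5·KHSO4·K2SO4), K2CO3, n-Bu4NHSO4 (cat.), MeCN–CH2(OMe)2–aq. Na2B4O7/Na2H2EDTA buffer (pH 10.5), 0 °C
Reagents that add atoms: potassium peroxymonosulfate (active salt of Oxone), [K+].[O-]S(=O)(=O)OO
Why: Shi epoxidation with the same catalyst and the same facial sense as step 4, setting both stereocentres of the ring B half as (2S,3S).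

Step 8
Reactants: 10 (2S,3S)-3-methyl-2-[2,3,5-tris(benzyloxy)-4-methoxyphenyl]oxirane
Product: 11 (1R,2S)-1-(benzyloxy)-1-[2,3,5-tris(benzyloxy)-4-methoxyphenyl]propan-2-ol
Conditions: BnOH (5 equiv), BF3·OEt2 (10 mol%), CH2Cl2, −40 °C
Reagents that add atoms: benzyl alcohol, OCc1ccccc1
Why: Lewis-acid-catalysed epoxide alcoholysis; excess BnOH attacks the activated benzylic carbon in a borderline SN2 manner with inversion (S → R) while C2 keeps S, and the out-of-plane alkoxy groups limit cation character and stereochemical leakage.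

Step 9
Reactants: 11 (1R,2S)-1-(benzyloxy)-1-[2,3,5-tris(benzyloxy)-4-methoxyphenyl]propan-2-ol
Product: 12 (1R,2S)-1-(benzyloxy)-1-[2,3,5-tris(benzyloxy)-6-iodo-4-methoxyphenyl]propan-2-ol
Conditions: NIS (1.1 equiv), CF3CO2H (0.2 equiv), MeCN, 0 °C → rt
Reagents that add atoms: N-iodosuccinimide, O=C1CCC(=O)N1I
Why: Electrophilic aromatic iodination at the only free position of the core ring, which is ortho and para to benzyloxy groups; the stereocentres are not touched.

Step 10
Reactants: 12 (1R,2S)-1-(benzyloxy)-1-[2,3,5-tris(benzyloxy)-6-iodo-4-methoxyphenyl]propan-2-ol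
Product: 13 triethyl{[(1R,2S)-1-(benzyloxy)-1-[2,3,5-tris(benzyloxy)-6-iodo-4-methoxyphenyl]propan-2-yl]oxy}silane
Conditions: Et3SiOTf (1.3 equiv), 2,6-lutidine, CH2Cl2, −78 → 0 °C
Reagents that add atoms: triethylsilyl trifluoromethanesulfonate, CC[Si](CC)(CC)OS(=O)(=O)C(F)(F)F
Why: Silylation of the hindered secondary alcohol with a silyl triflate; the TES ether masks the carbinol so that it cannot lactonise onto the acid made next.

Step 11
Reactants: 13 triethyl{[(1R,2S)-1-(benzyloxy)-1-[2,3,5-tris(benzyloxy)-6-iodo-4-methoxyphenyl]propan-2-yl]oxy}silane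
Product: 15 2,4,5-tris(benzyloxy)-6-[(1R,2S)-1-(benzyloxy)-2-(triethylsilyloxy)propyl]-3-methoxybenzoic acid, via arylmagnesium chloride 14 (not isolated)
Conditions: iPrMgCl·LiCl (1.3 equiv), THF, 0 °C → rt; CO2 (g), −20 °C → rt; cold 0.5 M HCl to pH 4
Reagents that add atoms: carbon dioxide, O=C=O
Why: Knochel iodine–magnesium exchange and carboxylation of the aryl Grignard; ethers and the silyl ether are inert, and the cold pH 4 work-up keeps the TES group.

Step 12
Reactants: 15 2,4,5-tris(benzyloxy)-6-[(1R,2S)-1-(benzyloxy)-2-(triethylsilyloxy)propyl]-3-methoxybenzoic acid; 7 (1S,2S)-1-(benzyloxy)-1-[3,5-bis(benzyloxy)-2-iodo-4-methoxyphenyl]propan-2-ol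
Product: 16 (1S,2R)-1-(benzyloxy)-1-[3,5-bis(benzyloxy)-2-iodo-4-methoxyphenyl]propan-2-yl 2,4,5-tris(benzyloxy)-6-[(1R,2S)-1-(benzyloxy)-2-(triethylsilyloxy)propyl]-3-methoxybenzoate
Conditions: PPh3 (1.5 equiv), DIAD (1.5 equiv), toluene, 0 °C → rt
Reagents that add atoms: none
Why: Mitsunobu esterification; the carboxylate of the di-ortho-substituted acid attacks the oxyphosphonium ion at carbon, so crowding at the carbonyl does not matter, and C2 of 7 is inverted (S → R).

Step 13
Reactants: 16 (1S,2R)-1-(benzyloxy)-1-[3,5-bis(benzyloxy)-2-iodo-4-methoxyphenyl]propan-2-yl 2,4,5-tris(benzyloxy)-6-[(1R,2S)-1-(benzyloxy)-2-(triethylsilyloxy)propyl]-3-methoxybenzoate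
Product: 19 2,4-bis(benzyloxy)-6-[(1S,2R)-1-(benzyloxy)-2-({2,4,5-tris(benzyloxy)-6-[(1R,2S)-1-(benzyloxy)-2-hydroxypropyl]-3-methoxybenzoyl}oxy)propyl]-3-methoxybenzoic acid, via arylmagnesium chloride 17 (not isolated), via silyl-protected acid 18 (not isolated)
Conditions: iPrMgCl·LiCl (1.2 equiv), THF, −30 °C, 30 min; CO2 (g), −30 → 0 °C; then 1 M HCl, THF–MeOH, 0 °C → rt
Reagents that add atoms: carbon dioxide, O=C=O
Why: Iodine–magnesium exchange and carboxylation at −30 °C, where the di-ortho-substituted (mesitoate-like) ester resists both the reagent and the aryl Grignard; the acidic work-up then cleaves the TES ether by hydrolysis without touching a stereocentre.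

Step 14
Reactants: 19 2,4-bis(benzyloxy)-6-[(1S,2R)-1-(benzyloxy)-2-({2,4,5-tris(benzyloxy)-6-[(1R,2S)-1-(benzyloxy)-2-hydroxypropyl]-3-methoxybenzoyl}oxy)propyl]-3-methoxybenzoic acid
Product: 20 heptabenzyl ether of the target (12-membered dilactone; all five phenols and both benzylic hydroxyls as benzyl ethers)
Conditions: PPh3 (5 equiv), DIAD (5 equiv), toluene (2 mM, slow addition of 19), 0 °C → rt
Reagents that add atoms: none
Why: Mitsunobu macrolactonization at high dilution, the standard closure for 2,6-disubstituted benzoate macrolides; intramolecular carboxylate SN2 inverts the ring B side-chain carbinol (S → R) and sets the last stereocentre.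

Step 15
Reactants: 20 heptabenzyl ether of the target
Product: 21 CNP0086623.1 (target)
Conditions: H2 (1 atm), Pd(OH)2/C, EtOAc–MeOH, rt; filtration and concentration under argon
Reagents that add atoms: none
Why: Catalytic hydrogenolysis of seven benzyl ethers; the unhindered PhCH2–O bonds cleave much faster than the crowded secondary benzylic C–O bonds, and neutral conditions avoid phthalide formation and keep the hydroquinone ring from oxidising.

**Compound list**
1 | 3,5-dihydroxy-4-methoxybenzaldehyde | COc1c(O)cc(C=O)cc1O | starting material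
2 | 3,5-bis(benzyloxy)-4-methoxybenzaldehyde | COc1c(OCc2ccccc2)cc(C=O)cc1OCc1ccccc1 | intermediate
3 | 3,5-bis(benzyloxy)-2-iodo-4-methoxybenzaldehyde | COc1c(OCc2ccccc2)cc(C=O)c(I)c1OCc1ccccc1 | intermediate
4 | 1,3-bis(benzyloxy)-4-iodo-2-methoxy-5-[(E)-prop-1-en-1-yl]benzene | C/C=C/c1cc(OCc2ccccc2)c(OC)c(OCc2ccccc2)c1I | intermediate
5 | (2S,3S)-2-[3,5-bis(benzyloxy)-2-iodo-4-methoxyphenyl]-3-methyloxirane | C[C@@H]1O[C@H]1c1cc(OCc2ccccc2)c(OC)c(OCc2ccccc2)c1I | intermediate
6 | (1S,2S)-1-(benzyloxy)-1-[3,5-bis(benzyloxy)-2-iodo-4-methoxyphenyl]propan-2-yl bis(pentafluorophenyl)borinate | C[C@H](OB(c1c(F)c(F)c(F)c(F)c1F)c1c(F)c(F)c(F)c(F)c1F)[C@@H](OCc1ccccc1)c1cc(OCc2ccccc2)c(OC)c(OCc2ccccc2)c1I | intermediate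
7 | (1S,2S)-1-(benzyloxy)-1-[3,5-bis(benzyloxy)-2-iodo-4-methoxyphenyl]propan-2-ol | C[C@H](O)[C@@H](OCc1ccccc1)c1cc(OCc2ccccc2)c(OC)c(OCc2ccccc2)c1I | intermediate
8 | potassium 2,4-bis(benzyloxy)-3-methoxy-6-[(E)-prop-1-en-1-yl]phenolate | C/C=C/c1cc(OCc2ccccc2)c(OC)c(OCc2ccccc2)c1[O-].[K+] | intermediate
9 | 1,3,4-tris(benzyloxy)-2-methoxy-5-[(E)-prop-1-en-1-yl]benzene | C/C=C/c1cc(OCc2ccccc2)c(OC)c(OCc2ccccc2)c1OCc1ccccc1 | intermediate
10 | (2S,3S)-3-methyl-2-[2,3,5-tris(benzyloxy)-4-methoxyphenyl]oxirane | C[C@@H]1O[C@H]1c1cc(OCc2ccccc2)c(OC)c(OCc2ccccc2)c1OCc1ccccc1 | intermediate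
11 | (1R,2S)-1-(benzyloxy)-1-[2,3,5-tris(benzyloxy)-4-methoxyphenyl]propan-2-ol | C[C@H](O)[C@H](OCc1ccccc1)c1cc(OCc2ccccc2)c(OC)c(OCc2ccccc2)c1OCc1ccccc1 | intermediate
12 | (1R,2S)-1-(benzyloxy)-1-[2,3,5-tris(benzyloxy)-6-iodo-4-methoxyphenyl]propan-2-ol | C[C@H](O)[C@H](OCc1ccccc1)c1c(I)c(OCc2ccccc2)c(OC)c(OCc2ccccc2)c1OCc1ccccc1 | intermediate
13 | triethyl{[(1R,2S)-1-(benzyloxy)-1-[2,3,5-tris(benzyloxy)-6-iodo-4-methoxyphenyl]propan-2-yl]oxy}silane | C[C@H](O[Si](CC)(CC)CC)[C@H](OCc1ccccc1)c1c(I)c(OCc2ccccc2)c(OC)c(OCc2ccccc2)c1OCc1ccccc1 | intermediate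
14 | arylmagnesium chloride from 13 (MgCl in place of I) | C[C@H](O[Si](CC)(CC)CC)[C@H](OCc1ccccc1)c1c([Mg]Cl)c(OCc2ccccc2)c(OC)c(OCc2ccccc2)c1OCc1ccccc1 | intermediate
15 | 2,4,5-tris(benzyloxy)-6-[(1R,2S)-1-(benzyloxy)-2-(triethylsilyloxy)propyl]-3-methoxybenzoic acid | C[C@H](O[Si](CC)(CC)CC)[C@H](OCc1ccccc1)c1c(C(=O)O)c(OCc2ccccc2)c(OC)c(OCc2ccccc2)c1OCc1ccccc1 | intermediate
16 | (1S,2R)-1-(benzyloxy)-1-[3,5-bis(benzyloxy)-2-iodo-4-methoxyphenyl]propan-2-yl 2,4,5-tris(benzyloxy)-6-[(1R,2S)-1-(benzyloxy)-2-(triethylsilyloxy)propyl]-3-methoxybenzoate | C[C@@H](OC(=O)c1c(OCc2ccccc2)c(OC)c(OCc2ccccc2)c(OCc2ccccc2)c1[C@@H](OCc1ccccc1)[C@H](C)O[Si](CC)(CC)CC)[C@@H](OCc1ccccc1)c1cc(OCc2ccccc2)c(OC)c(OCc2ccccc2)c1I | intermediate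
17 | arylmagnesium chloride from 16 (MgCl in place of I on ring A) | C[C@@H](OC(=O)c1c(OCc2ccccc2)c(OC)c(OCc2ccccc2)c(OCc2ccccc2)c1[C@@H](OCc1ccccc1)[C@H](C)O[Si](CC)(CC)CC)[C@@H](OCc1ccccc1)c1cc(OCc2ccccc2)c(OC)c(OCc2ccccc2)c1[Mg]Cl | intermediate
18 | triethylsilyl-protected seco acid (CO2H in place of I of 16) | C[C@@H](OC(=O)c1c(OCc2ccccc2)c(OC)c(OCc2ccccc2)c(OCc2ccccc2)c1[C@@H](OCc1ccccc1)[C@H](C)O[Si](CC)(CC)CC)[C@@H](OCc1ccccc1)c1cc(OCc2ccccc2)c(OC)c(OCc2ccccc2)c1C(=O)O | intermediate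
19 | 2,4-bis(benzyloxy)-6-[(1S,2R)-1-(benzyloxy)-2-({2,4,5-tris(benzyloxy)-6-[(1R,2S)-1-(benzyloxy)-2-hydroxypropyl]-3-methoxybenzoyl}oxy)propyl]-3-methoxybenzoic acid | C[C@@H](OC(=O)c1c(OCc2ccccc2)c(OC)c(OCc2ccccc2)c(OCc2ccccc2)c1[C@@H](OCc1ccccc1)[C@H](C)O)[C@@H](OCc1ccccc1)c1cc(OCc2ccccc2)c(OC)c(OCc2ccccc2)c1C(=O)O | intermediate
20 | heptabenzyl ether of the target: 12-membered dilactone, ring A side chain (1S,2R), ring B side chain (1R,2R), all seven hydroxyls as benzyl ethers | COc1c(OCc3ccccc3)cc2c(c1OCc3ccccc3)C(=O)O[C@H](C)[C@H](OCc1ccccc1)c1c(OCc3ccccc3)c(OCc3ccccc3)c(OC)c(OCc3ccccc3)c1C(=O)O[C@H](C)[C@H]2OCc1ccccc1 | intermediate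
21 | CNP0086623.1: 12-membered dilactone of the 2,4-dihydroxy-3-methoxybenzoate (ring A) and 2,4,5-trihydroxy-3-methoxybenzoate (ring B) units, each carrying an ortho 1-hydroxy-2-(acyloxy)propyl chain, (1S,2R) on ring A and (1R,2R) on ring B | COc1c(O)cc2c(c1O)C(=O)O[C@H](C)[C@H](O)c1c(O)c(O)c(OC)c(O)c1C(=O)O[C@H](C)[C@H]2O | target

**Step count**
Total: 15 steps. Longest linear sequence: 13 steps (steps 1, 2, 3, 6, 7, 8, 9, 10, 11, 12, 13, 14, 15).

**Three steps most likely to fail**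

Step 5 (new boron-delivered retentive benzyloxylation). The strong Lewis acid may instead cause Meinwald rearrangement to the aryl ketone, or the stereochemistry may leak. The fallback uses known chemistry and replaces retentive opening of the trans-epoxide by invertive opening of a cis-epoxide. It sets out from aldehyde 3. A Z-selective Wittig olefination (EtPPh3Br, NaN(SiMe3)2, THF, −78 °C; ortho-substituted benzaldehydes give high Z ratios) gives 1,3-bis(benzyloxy)-4-iodo-2-methoxy-5-[(Z)-prop-1-en-1-yl]benzene F1. Epoxidation with Shi's glucose-derived N-aryl oxazolidinone ketone for cis-olefins and Oxone (enantiomer of the ketone chosen for this sense) gives (2R,3S)-2-[3,5-bis(benzyloxy)-2-iodo-4-methoxyphenyl]-3-methyloxirane F2. BnOH with catalytic BF3·OEt2 at −40 °C, as in step 8, then opens the benzylic carbon with inversion (R → S), and the route is rejoined at 7.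

Step 13 (iodine–magnesium exchange and carboxylation next to an ester, with silyl ether cleavage in the work-up). The aryl Grignard 17 can attack the ester on its own side chain through a six-membered transition state, and the acidic work-up could start translactonization. The fallback replaces the organomagnesium route by palladium acyl chemistry and sets out from 16. Alkoxycarbonylation (Pd(OAc)2, Xantphos, CO 1 atm, Et3N, 2-(trimethylsilyl)ethanol, toluene, 80 °C) gives the 2-(trimethylsilyl)ethyl ester of silyl-protected acid 18, F3. Tris(dimethylamino)sulfonium difluorotrimethylsilicate in DMF (0 °C → rt) then removes the silylethyl ester and the TES ether together under near-neutral conditions, and the route is rejoined at 19.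

Step 14 (Mitsunobu macrolactonization). The carbinol sits next to a hexasubstituted arene, so elimination or oligomerisation may win. The fallback activates the alcohol as a sulfonate before the acid exists and closes the ring by cesium carboxylate displacement (Kruizinga–Kellogg); it sets out from 16. HF·pyridine (THF, 0 °C) gives (1S,2R)-1-(benzyloxy)-1-[3,5-bis(benzyloxy)-2-iodo-4-methoxyphenyl]propan-2-yl 2,4,5-tris(benzyloxy)-6-[(1R,2S)-1-(benzyloxy)-2-hydroxypropyl]-3-methoxybenzoate F4. MsCl/Et3N (CH2Cl2, −20 °C) gives the corresponding methanesulfonate F5. iPrMgCl·LiCl (THF, −30 °C) gives the arylmagnesium chloride of the methanesulfonate F6, and CO2 with cold acidic work-up gives the methanesulfonate carboxylic acid F7. Cs2CO3 in DMF (60 °C, 2 mM) then closes the ring by intramolecular SN2 with inversion at the carbinol carbon (S → R), and the route is rejoined at 20.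

**Further compounds**
F1 | step 5 | 1,3-bis(benzyloxy)-4-iodo-2-methoxy-5-[(Z)-prop-1-en-1-yl]benzene | C/C=C\c1cc(OCc2ccccc2)c(OC)c(OCc2ccccc2)c1I
F2 | step 5 | (2R,3S)-2-[3,5-bis(benzyloxy)-2-iodo-4-methoxyphenyl]-3-methyloxirane | C[C@@H]1O[C@@H]1c1cc(OCc2ccccc2)c(OC)c(OCc2ccccc2)c1I
F3 | step 13 | 2-(trimethylsilyl)ethyl ester of silyl-protected acid 18 | C[C@@H](OC(=O)c1c(OCc2ccccc2)c(OC)c(OCc2ccccc2)c(OCc2ccccc2)c1[C@@H](OCc1ccccc1)[C@H](C)O[Si](CC)(CC)CC)[C@@H](OCc1ccccc1)c1cc(OCc2ccccc2)c(OC)c(OCc2ccccc2)c1C(=O)OCC[Si](C)(C)C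
F4 | step 14 | (1S,2R)-1-(benzyloxy)-1-[3,5-bis(benzyloxy)-2-iodo-4-methoxyphenyl]propan-2-yl 2,4,5-tris(benzyloxy)-6-[(1R,2S)-1-(benzyloxy)-2-hydroxypropyl]-3-methoxybenzoate | C[C@@H](OC(=O)c1c(OCc2ccccc2)c(OC)c(OCc2ccccc2)c(OCc2ccccc2)c1[C@@H](OCc1ccccc1)[C@H](C)O)[C@@H](OCc1ccccc1)c1cc(OCc2ccccc2)c(OC)c(OCc2ccccc2)c1I
F5 | step 14 | methanesulfonate of F4 at the free secondary hydroxyl | C[C@@H](OC(=O)c1c(OCc2ccccc2)c(OC)c(OCc2ccccc2)c(OCc2ccccc2)c1[C@@H](OCc1ccccc1)[C@H](C)OS(C)(=O)=O)[C@@H](OCc1ccccc1)c1cc(OCc2ccccc2)c(OC)c(OCc2ccccc2)c1I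
F6 | step 14 | arylmagnesium chloride from F5 (MgCl in place of I) | C[C@@H](OC(=O)c1c(OCc2ccccc2)c(OC)c(OCc2ccccc2)c(OCc2ccccc2)c1[C@@H](OCc1ccccc1)[C@H](C)OS(C)(=O)=O)[C@@H](OCc1ccccc1)c1cc(OCc2ccccc2)c(OC)c(OCc2ccccc2)c1[Mg]Cl
F7 | step 14 | methanesulfonate carboxylic acid (CO2H in place of I of F5) | C[C@@H](OC(=O)c1c(OCc2ccccc2)c(OC)c(OCc2ccccc2)c(OCc2ccccc2)c1[C@@H](OCc1ccccc1)[C@H](C)OS(C)(=O)=O)[C@@H](OCc1ccccc1)c1cc(OCc2ccccc2)c(OC)c(OCc2ccccc2)c1C(=O)O
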